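**Retrosynthetic overview**

- Ring numbering: C1 (bears C7H2OH), C2 (ketone), C3 (epoxy-ester oxygen O3), C4 (isopropyl, methine C8), C5 (angelate oxygen O5), C6 (vinyl CH). The plan rests on two features: C4 and C5 carry isopropyl and oxygen side by side as in isopulegol, and C5–C6=C1–C2 is a cis alkene between two oxygenated carbons, which is an oxidatively opened furan.
- Late stage: C7–OH from its silyl ether, the O3 ester from (2R,3R)-epoxyangelic acid (made from angelic acid by asymmetric epoxidation), the O5 angelate by invertive Mitsunobu esterification, isopropyl from isopropenyl.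
- Key disconnection C4–C5: Lewis-acid carbonyl-ene closure of a (Z)-4-oxo-enal. This forms the only carbocycle; the oxirane arrives ready-made in the acid.
- The oxo-enal comes from a 2,3-disubstituted furan and singlet oxygen, and the furan from furan-3-methanol and but-2-ynal. C3 is set by oxazaborolidine reduction of the furyl propynyl ketone (bulky furyl against rod-like alkynyl, a cleaner contest than furyl against dimethylvinyl); the alkyne is then methylated to the dimethylvinyl group.

Key step: step 8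

Remark: but-2-ynal is taken as a purchasable reagent; otherwise it is released from its commercial diethyl acetal with aqueous formic acid just before use.

**Route**

Step 1
Reactants: 1 furan-3-methanol; 2 but-2-ynal
Product: 4 rac-1-[3-(hydroxymethyl)furan-2-yl]but-2-yn-1-ol, via 2-lithio-3-(lithiooxymethyl)furan 3 (not isolated)
Conditions: 1, n-BuLi (2.1 equiv), THF, −78 → 0 °C; then 2, −78 °C; H2O
Reagents that add atoms: none
Why: Alkoxide-directed ortho-lithiation removes the C2 proton (α to the ring oxygen and ortho to CH2OLi) and the aryllithium adds 1,2 to the ynal; the carbinol forms racemic and is corrected in steps 3 and 4.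

Step 2
Reactants: 4 rac-1-[3-(hydroxymethyl)furan-2-yl]but-2-yn-1-ol
Product: 5 rac-1-[3-({[tert-butyl(diphenyl)silyl]oxy}methyl)furan-2-yl]but-2-yn-1-ol
Conditions: TBDPSCl (1.05 equiv), imidazole, CH2Cl2, −20 → 0 °C
Reagents that add atoms: tert-butyl(chloro)diphenylsilane, CC(C)(C)[Si](Cl)(c1ccccc1)c1ccccc1
Why: Silyl ether formation with the bulky chlorosilane should take the primary hydroxyl in preference to the hindered secondary one.

Step 3
Reactants: 5 rac-1-[3-({[tert-butyl(diphenyl)silyl]oxy}methyl)furan-2-yl]but-2-yn-1-ol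
Product: 6 1-[3-({[tert-butyl(diphenyl)silyl]oxy}methyl)furan-2-yl]but-2-yn-1-one
Conditions: MnO2 (activated, excess), CH2Cl2, rt
Reagents that add atoms: none
Why: MnO2 oxidation of a doubly activated (furfurylic and propargylic) alcohol under neutral conditions; furan and silyl ether are inert.

Step 4
Reactants: 6 1-[3-({[tert-butyl(diphenyl)silyl]oxy}methyl)furan-2-yl]but-2-yn-1-one
Product: 7 (1S)-1-[3-({[tert-butyl(diphenyl)silyl]oxy}methyl)furan-2-yl]but-2-yn-1-ol
Conditions: (R)-2-methyl-CBS-oxazaborolidine (1.0 equiv), BH3·SMe2 (1.2 equiv), THF, −30 °C; MeOH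
Reagents that add atoms: none
Why: Corey–Bakshi–Shibata reduction; the ketone should bind boron anti to the bulky 3-substituted furyl group and syn to the slim propynyl group, so the (R)-catalyst delivers hydride to the face that gives the S carbinol (the sense by which it turns acetophenone into (S)-1-phenylethanol).

Step 5
Reactants: 7 (1S)-1-[3-({[tert-butyl(diphenyl)silyl]oxy}methyl)furan-2-yl]but-2-yn-1-ol
Product: 8 (1S)-1-[3-({[tert-butyl(diphenyl)silyl]oxy}methyl)furan-2-yl]-3-methylbut-2-en-1-ol
Conditions: MeMgBr (5 equiv), Fe(acac)3 (15 mol%), THF, −78 → 0 °C; H2O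
Reagents that add atoms: methylmagnesium bromide, C[Mg]Br
Why: Iron-catalysed, alkoxide-directed carbomagnesiation of the propargylic alcohol should place methyl on the alkyne carbon distal to the alkoxide and magnesium on the proximal one; protonation gives the alkene, whose distal carbon now carries two methyl groups so that geometry is no issue, and the carbinol centre is untouched.

Step 6
Reactants: 8 (1S)-1-[3-({[tert-butyl(diphenyl)silyl]oxy}methyl)furan-2-yl]-3-methylbut-2-en-1-ol
Product: 9 tert-butyl({(1S)-1-[3-({[tert-butyl(diphenyl)silyl]oxy}methyl)furan-2-yl]-3-methylbut-2-en-1-yl}oxy)dimethylsilane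
Conditions: TBSCl, imidazole, DMAP (cat.), DMF, rt
Reagents that add atoms: tert-butyl(chloro)dimethylsilane, CC(C)(C)[Si](C)(C)Cl
Why: Imidazole-promoted silylation forms the O–Si bond only, under non-acidic conditions that should not ionise the furfurylic allylic carbinol; configuration is retained.

Step 7
Reactants: 9 tert-butyl({(1S)-1-[3-({[tert-butyl(diphenyl)silyl]oxy}methyl)furan-2-yl]-3-methylbut-2-en-1-yl}oxy)dimethylsilane
Product: 11 (2Z,5S)-5-[(tert-butyldimethylsilyl)oxy]-3-{[(tert-butyldiphenylsilyl)oxy]methyl}-7-methyl-4-oxoocta-2,6-dienal, via furan 2,5-endoperoxide 10 (not isolated)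
Conditions: O2, visible light, tetraphenylporphyrin (cat.), CH2Cl2, −78 °C; then Me2S, −78 → 0 °C; crude 11 used at once
Reagents that add atoms: dioxygen, O=O
Why: Singlet oxygen adds [4+2] across furan C2/C5, which should be far faster than the Schenck ene reaction at the hindered trisubstituted alkene; Me2S reduces the endoperoxide, which collapses to the 1,4-dicarbonyl with the former furan C3=C4 bond kept as the cis alkene, and the silyloxy centre is not touched.

Step 8
Reactants: 11 (2Z,5S)-5-[(tert-butyldimethylsilyl)oxy]-3-{[(tert-butyldiphenylsilyl)oxy]methyl}-7-methyl-4-oxoocta-2,6-dienal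
Product: 12 (4S,5R,6S)-6-[(tert-butyldimethylsilyl)oxy]-2-{[(tert-butyldiphenylsilyl)oxy]methyl}-4-hydroxy-5-(prop-1-en-2-yl)cyclohex-2-en-1-one (OH and OTBS both trans to isopropenyl)
Conditions: Me2AlCl (1.5 equiv), CH2Cl2, −78 → −40 °C; cold H2O
Reagents that add atoms: none
Why: Me2AlCl binds the C5 aldehyde oxygen, C4 of the trisubstituted alkene attacks C5 while positive charge builds at tertiary C8, and a hydrogen of a C8 methyl group passes to the aluminium-bound oxygen through a six-centre array, so the C4–C5 bond, the C5 alkoxide and the isopropenyl group arise in one event (type-1 intramolecular carbonyl-ene reaction, Prins-like in charge distribution). The closest known reactions are the Lewis-acid cyclisations of citronellal to isopulegol and of neral to isopiperitenol, the latter also with a cis enal inside the forming ring; the 4-oxo group here only makes the aldehyde a stronger enophile. The one ring closes as a six-membered carbocycle by exo attack on the aldehyde carbon (6-exo-trig) through a half-chair held by the cis C1=C6 alkene. The C4 centre is set by C3: allylic 1,3-strain against the cis methyl on C8 keeps C3–H in the alkene plane, the OTBS group then sits pseudo-equatorial, and C5 adds to the alkene face that leaves isopropenyl trans to O3. The C5 centre is set by the chair-like arrangement with the aldehyde oxygen pseudo-equatorial and gauche to C8, as the hydrogen shift demands, which should give OH trans to isopropenyl as in isopulegol. The step needs activation of the aldehyde in preference to the C2 ketone and retention of the cis alkene, which the lower hindrance and higher basicity of the aldehyde oxygen, the proton-scavenging alkylaluminium reagent and the low temperature should secure.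

Step 9
Reactants: 12 (4S,5R,6S)-6-[(tert-butyldimethylsilyl)oxy]-2-{[(tert-butyldiphenylsilyl)oxy]methyl}-4-hydroxy-5-(prop-1-en-2-yl)cyclohex-2-en-1-one
Product: 13 (4S,5R,6S)-6-[(tert-butyldimethylsilyl)oxy]-2-{[(tert-butyldiphenylsilyl)oxy]methyl}-4-hydroxy-5-(propan-2-yl)cyclohex-2-en-1-one
Conditions: H2 (1 atm), RhCl(PPh3)3 (5 mol%), benzene, rt
Reagents that add atoms: none
Why: Homogeneous hydrogenation with RhCl(PPh3)3 should reduce the unhindered 1,1-disubstituted alkene and leave the trisubstituted conjugated C1=C6 bond, as in the conversion of carvone to carvotanacetone; no stereocentre is formed.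

Step 10
Reactants: 13 (4S,5R,6S)-6-[(tert-butyldimethylsilyl)oxy]-2-{[(tert-butyldiphenylsilyl)oxy]methyl}-4-hydroxy-5-(propan-2-yl)cyclohex-2-en-1-one; 14 angelic acid ((2Z)-2-methylbut-2-enoic acid)
Product: 15 (1R,5S,6R)-5-[(tert-butyldimethylsilyl)oxy]-3-{[(tert-butyldiphenylsilyl)oxy]methyl}-4-oxo-6-(propan-2-yl)cyclohex-2-en-1-yl (2Z)-2-methylbut-2-enoate (angelate cis to isopropyl)
Conditions: PPh3, DIAD, toluene, 0 °C → rt
Reagents that add atoms: none
Why: Mitsunobu esterification: the C5 hydroxyl is activated as the alkoxyphosphonium ion and displaced by angelate with inversion (SN2), placing O5 cis to isopropyl; the pseudo-equatorial leaving group has no anti-periplanar hydrogen on C4, which disfavours elimination, and the neutral medium should preserve the Z acid.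

Step 11
Reactants: 15 (1R,5S,6R)-5-[(tert-butyldimethylsilyl)oxy]-3-{[(tert-butyldiphenylsilyl)oxy]methyl}-4-oxo-6-(propan-2-yl)cyclohex-2-en-1-yl (2Z)-2-methylbut-2-enoate
Product: 16 (1R,5S,6S)-3-{[(tert-butyldiphenylsilyl)oxy]methyl}-5-hydroxy-4-oxo-6-(propan-2-yl)cyclohex-2-en-1-yl (2Z)-2-methylbut-2-enoate (the change of the C6 descriptor is a priority effect only)
Conditions: 48% aq. HF (dilute), MeCN, 0 °C, monitored
Reagents that add atoms: none
Why: Protodesilylation with dilute HF should cleave the secondary TBS ether well before the more acid-stable TBDPS ether; angelate and enone are untouched.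

Step 12
Reactants: 14 angelic acid
Product: 17 (2Z)-2-methylbut-2-en-1-ol
Conditions: LiAlH4, Et2O, 0 °C → rt; aq. NaOH work-up
Reagents that add atoms: none
Why: Hydride reduction of the carboxylic acid to the primary allylic alcohol; the β-alkyl trisubstituted alkene is not reduced and keeps its Z geometry.

Step 13
Reactants: 17 (2Z)-2-methylbut-2-en-1-ol
Product: 18 [(2S,3R)-2,3-dimethyloxiran-2-yl]methanol
Conditions: Ti(OiPr)4 (10 mol%), L-(+)-diethyl tartrate (12 mol%), t-BuOOH (anhydrous), 4 Å sieves, CH2Cl2, −20 °C; non-aqueous work-up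
Reagents that add atoms: tert-butyl hydroperoxide, CC(C)(C)OO
Why: Katsuki–Sharpless asymmetric epoxidation: with L-(+)-tartrate oxygen is delivered to the alkene face that gives the (2S,3R)-epoxy alcohol (the same facial sense that turns (E)-hex-2-en-1-ol into its (2S,3S)-epoxide); the cis relation of CH2OH and the C3 methyl is carried over from the Z alkene.

Step 14
Reactants: 18 [(2S,3R)-2,3-dimethyloxiran-2-yl]methanol
Product: 19 (2R,3R)-2,3-dimethyloxirane-2-carboxylic acid
Conditions: RuCl3 (2 mol%), NaIO4 (3 equiv), MeCN/EtOAc/H2O, 0 °C → rt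
Reagents that add atoms: sodium periodate, [Na+].[O-]I(=O)(=O)=O; water, O
Why: RuO4-catalysed oxidation of the primary alcohol through the aldehyde hydrate to the acid leaves the oxirane intact; the C2 descriptor changes from S to R only because CO2H outranks C3.

Step 15
Reactants: 16 (1R,5S,6S)-3-{[(tert-butyldiphenylsilyl)oxy]methyl}-5-hydroxy-4-oxo-6-(propan-2-yl)cyclohex-2-en-1-yl (2Z)-2-methylbut-2-enoate; 19 (2R,3R)-2,3-dimethyloxirane-2-carboxylic acid
Product: 21 (1S,5R,6R)-3-{[(tert-butyldiphenylsilyl)oxy]methyl}-5-{[(2Z)-2-methylbut-2-enoyl]oxy}-2-oxo-6-(propan-2-yl)cyclohex-3-en-1-yl (2R,3R)-2,3-dimethyloxirane-2-carboxylate, via mixed carboxylic anhydride 20 (not isolated)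
Conditions: 19, 2,4,6-trichlorobenzoyl chloride, Et3N, toluene, rt; then 16, DMAP (0.3 equiv), 0 °C → rt
Reagents that add atoms: none
Why: Yamaguchi esterification: the acid is activated as the mixed anhydride and DMAP transfers the epoxy-acyl group to O3; no bond to C3 or to the oxirane carbons is broken, so all stereocentres are retained.

Step 16
Reactants: 21 (1S,5R,6R)-3-{[(tert-butyldiphenylsilyl)oxy]methyl}-5-{[(2Z)-2-methylbut-2-enoyl]oxy}-2-oxo-6-(propan-2-yl)cyclohex-3-en-1-yl (2R,3R)-2,3-dimethyloxirane-2-carboxylate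
Product: 22 (1S,5R,6R)-3-(hydroxymethyl)-5-{[(2Z)-2-methylbut-2-enoyl]oxy}-2-oxo-6-(propan-2-yl)cyclohex-3-en-1-yl (2R,3R)-2,3-dimethyloxirane-2-carboxylate (CNP0293054.1)
Conditions: HF·pyridine, pyridine, THF, 0 °C → rt
Reagents that add atoms: none
Why: Fluoride cleavage of the primary silyl ether under buffered, weakly acidic conditions, under which both esters, the oxirane and the enone should be stable and acyl migration to O7 is not promoted.

**Compound list**

1 | furan-3-methanol | OCc1ccoc1 | starting material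
2 | but-2-ynal | CC#CC=O | starting material
3 | 2-lithio-3-(lithiooxymethyl)furan | [Li]OCc1ccoc1[Li] | intermediate (not isolated)
4 | rac-1-[3-(hydroxymethyl)furan-2-yl]but-2-yn-1-ol | CC#CC(O)c1occc1CO | intermediate
5 | rac-1-[3-({[tert-butyl(diphenyl)silyl]oxy}methyl)furan-2-yl]but-2-yn-1-ol | CC#CC(O)c1occc1CO[Si](c2ccccc2)(c3ccccc3)C(C)(C)C | intermediate
6 | 1-[3-({[tert-butyl(diphenyl)silyl]oxy}methyl)furan-2-yl]but-2-yn-1-one | CC#CC(=O)c1occc1CO[Si](c2ccccc2)(c3ccccc3)C(C)(C)C | intermediate
7 | (1S)-1-[3-({[tert-butyl(diphenyl)silyl]oxy}methyl)furan-2-yl]but-2-yn-1-ol | CC#C[C@H](O)c1occc1CO[Si](c2ccccc2)(c3ccccc3)C(C)(C)C | intermediate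
8 | (1S)-1-[3-({[tert-butyl(diphenyl)silyl]oxy}methyl)furan-2-yl]-3-methylbut-2-en-1-ol | CC(C)=C[C@H](O)c1occc1CO[Si](c2ccccc2)(c3ccccc3)C(C)(C)C | intermediate
9 | tert-butyl({(1S)-1-[3-({[tert-butyl(diphenyl)silyl]oxy}methyl)furan-2-yl]-3-methylbut-2-en-1-yl}oxy)dimethylsilane | CC(C)=C[C@H](O[Si](C)(C)C(C)(C)C)c1occc1CO[Si](c2ccccc2)(c3ccccc3)C(C)(C)C | intermediate
10 | furan 2,5-endoperoxide of 9 (2,3,7-trioxabicyclo[2.2.1]hept-5-ene; side-chain centre S, bridgeheads as formed) | CC(C)=C[C@H](O[Si](C)(C)C(C)(C)C)C12OOC(O1)C=C2CO[Si](c3ccccc3)(c4ccccc4)C(C)(C)C | intermediate (not isolated)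
11 | (2Z,5S)-5-[(tert-butyldimethylsilyl)oxy]-3-{[(tert-butyldiphenylsilyl)oxy]methyl}-7-methyl-4-oxoocta-2,6-dienal | O=C/C=C(\C(=O)[C@@H](O[Si](C)(C)C(C)(C)C)C=C(C)C)CO[Si](c1ccccc1)(c1ccccc1)C(C)(C)C | intermediate (key-step precursor)
12 | (4S,5R,6S)-6-[(tert-butyldimethylsilyl)oxy]-2-{[(tert-butyldiphenylsilyl)oxy]methyl}-4-hydroxy-5-(prop-1-en-2-yl)cyclohex-2-en-1-one | O[C@H]1C=C(CO[Si](c2ccccc2)(c2ccccc2)C(C)(C)C)C(=O)[C@@H](O[Si](C)(C)C(C)(C)C)[C@@H]1C(C)=C | intermediate (key-step product)
13 | (4S,5R,6S)-6-[(tert-butyldimethylsilyl)oxy]-2-{[(tert-butyldiphenylsilyl)oxy]methyl}-4-hydroxy-5-(propan-2-yl)cyclohex-2-en-1-one | O[C@H]1C=C(CO[Si](c2ccccc2)(c2ccccc2)C(C)(C)C)C(=O)[C@@H](O[Si](C)(C)C(C)(C)C)[C@@H]1C(C)C | intermediate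
14 | angelic acid, (2Z)-2-methylbut-2-enoic acid | C/C=C(/C)C(=O)O | starting material
15 | (1R,5S,6R)-5-[(tert-butyldimethylsilyl)oxy]-3-{[(tert-butyldiphenylsilyl)oxy]methyl}-4-oxo-6-(propan-2-yl)cyclohex-2-en-1-yl (2Z)-2-methylbut-2-enoate | C/C=C(/C)C(=O)O[C@@H]1C=C(CO[Si](c2ccccc2)(c2ccccc2)C(C)(C)C)C(=O)[C@@H](O[Si](C)(C)C(C)(C)C)[C@@H]1C(C)C | intermediate
16 | (1R,5S,6S)-3-{[(tert-butyldiphenylsilyl)oxy]methyl}-5-hydroxy-4-oxo-6-(propan-2-yl)cyclohex-2-en-1-yl (2Z)-2-methylbut-2-enoate | C/C=C(/C)C(=O)O[C@@H]1C=C(CO[Si](c2ccccc2)(c2ccccc2)C(C)(C)C)C(=O)[C@@H](O)[C@@H]1C(C)C | intermediate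
17 | (2Z)-2-methylbut-2-en-1-ol | C/C=C(/C)CO | intermediate
18 | [(2S,3R)-2,3-dimethyloxiran-2-yl]methanol | OC[C@]1(C)O[C@@H]1C | intermediate
19 | (2R,3R)-2,3-dimethyloxirane-2-carboxylic acid | OC(=O)[C@]1(C)O[C@@H]1C | intermediate
20 | (2R,3R)-2,3-dimethyloxirane-2-carboxylic 2,4,6-trichlorobenzoic anhydride | Clc1cc(Cl)c(C(=O)OC(=O)[C@]2(C)O[C@@H]2C)c(Cl)c1 | intermediate (not isolated)
21 | (1S,5R,6R)-3-{[(tert-butyldiphenylsilyl)oxy]methyl}-5-{[(2Z)-2-methylbut-2-enoyl]oxy}-2-oxo-6-(propan-2-yl)cyclohex-3-en-1-yl (2R,3R)-2,3-dimethyloxirane-2-carboxylate | C/C=C(/C)C(=O)O[C@@H]1C=C(CO[Si](c2ccccc2)(c2ccccc2)C(C)(C)C)C(=O)[C@@H](OC(=O)[C@]3(C)O[C@@H]3C)[C@@H]1C(C)C | intermediate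
22 | (1S,5R,6R)-3-(hydroxymethyl)-5-{[(2Z)-2-methylbut-2-enoyl]oxy}-2-oxo-6-(propan-2-yl)cyclohex-3-en-1-yl (2R,3R)-2,3-dimethyloxirane-2-carboxylate | C/C=C(/C)C(=O)O[C@@H]1C=C(CO)C(=O)[C@@H](OC(=O)[C@]2(C)O[C@@H]2C)[C@@H]1C(C)C | target

Total step count: 16. Longest linear sequence: 13 (steps 1–11, 15, 16).

**Steps most likely to fail**

1. Step 8 (carbonyl-ene closure). The hydrogen shift from the C8 methyl may lag behind C–C bond formation, so that the C8 cation is diverted into chloride capture or alkene-isomer mixtures, and the cis oxo-enal may isomerise to the trans form before closing. Fallback, from 11 back to 13: run the closure as a stepwise Prins cyclisation with deliberate chloride capture (TiCl4, CH2Cl2, −78 °C, short contact). The same chair-like arrangement should give (4S,5R,6S)-6-[(tert-butyldimethylsilyl)oxy]-2-{[(tert-butyldiphenylsilyl)oxy]methyl}-5-(2-chloropropan-2-yl)-4-hydroxycyclohex-2-en-1-one F1. Radical dechlorination of the tertiary chloride (Bu3SnH, AIBN, toluene, 80 °C) then gives 13 directly, so the ene hydrogen transfer and the hydrogenation of step 9 are both bypassed.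

2. Step 10 (Mitsunobu with angelic acid). Displacement at the menthol-like C5 position by a weakly acidic carboxylic acid may be slow, letting elimination toward the dienone, acyl transfer with retention, or phosphine-induced Z to E isomerisation of the acid compete. Fallback, from 13 back to 15: separate inversion from acylation.
   - Mitsunobu reaction with the more acidic chloroacetic acid (PPh3, DIAD, toluene) gives the inverted (1R,5S,6R)-5-[(tert-butyldimethylsilyl)oxy]-3-{[(tert-butyldiphenylsilyl)oxy]methyl}-4-oxo-6-(propan-2-yl)cyclohex-2-en-1-yl chloroacetate F2.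
   - Thiourea with NaHCO3 in EtOH removes the chloroacetyl group under near-neutral conditions to give (4R,5R,6S)-6-[(tert-butyldimethylsilyl)oxy]-2-{[(tert-butyldiphenylsilyl)oxy]methyl}-4-hydroxy-5-(propan-2-yl)cyclohex-2-en-1-one F3 (OH cis to isopropyl).
   - Acylation with retention by (2Z)-2-methylbut-2-enoic 2,4,6-trichlorobenzoic anhydride F4 (made from 14, 2,4,6-trichlorobenzoyl chloride and Et3N; toluene, warm, no strong base) gives 15.

3. Step 5 (iron-catalysed methyl addition). Methyl transfer to the hindered furfurylic alkoxide may be slow or regio-unselective, leaving alkyne or giving the proximal-methyl isomer. Fallback, from 7 back to 8: trans-hydroalumination with NaAlH2(OCH2CH2OMe)2 in THF, followed by iodine at −78 °C, puts hydrogen on the proximal and iodine on the distal alkyne carbon, giving (1S,2Z)-1-[3-({[tert-butyl(diphenyl)silyl]oxy}methyl)furan-2-yl]-3-iodobut-2-en-1-ol F5. Negishi coupling with MeZnCl and Pd(PPh3)4 in THF then replaces iodine by methyl and gives 8.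

Further compounds
F1 | step 8 | (4S,5R,6S)-6-[(tert-butyldimethylsilyl)oxy]-2-{[(tert-butyldiphenylsilyl)oxy]methyl}-5-(2-chloropropan-2-yl)-4-hydroxycyclohex-2-en-1-one | O[C@H]1C=C(CO[Si](c2ccccc2)(c2ccccc2)C(C)(C)C)C(=O)[C@@H](O[Si](C)(C)C(C)(C)C)[C@@H]1C(C)(C)Cl
F2 | step 10 | (1R,5S,6R)-5-[(tert-butyldimethylsilyl)oxy]-3-{[(tert-butyldiphenylsilyl)oxy]methyl}-4-oxo-6-(propan-2-yl)cyclohex-2-en-1-yl chloroacetate | ClCC(=O)O[C@@H]1C=C(CO[Si](c2ccccc2)(c2ccccc2)C(C)(C)C)C(=O)[C@@H](O[Si](C)(C)C(C)(C)C)[C@@H]1C(C)C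
F3 | step 10 | (4R,5R,6S)-6-[(tert-butyldimethylsilyl)oxy]-2-{[(tert-butyldiphenylsilyl)oxy]methyl}-4-hydroxy-5-(propan-2-yl)cyclohex-2-en-1-one | O[C@@H]1C=C(CO[Si](c2ccccc2)(c2ccccc2)C(C)(C)C)C(=O)[C@@H](O[Si](C)(C)C(C)(C)C)[C@@H]1C(C)C
F4 | step 10 | (2Z)-2-methylbut-2-enoic 2,4,6-trichlorobenzoic anhydride | C/C=C(/C)C(=O)OC(=O)c1c(Cl)cc(Cl)cc1Cl
F5 | step 5 | (1S,2Z)-1-[3-({[tert-butyl(diphenyl)silyl]oxy}methyl)furan-2-yl]-3-iodobut-2-en-1-ol | C/C(I)=C/[C@H](O)c1occc1CO[Si](c2ccccc2)(c3ccccc3)C(C)(C)C
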